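**Assumption (remark on the chemistry):** magnesium bis(ethyl malonate) is used as a purchased reagent, and phloroglucinol is dried to its anhydrous form before step 6, because water of crystallisation would hydrolyse and decarboxylate the β-ketoester. Unit 1 is the flavone whose ring B carries the ether at C4'; unit 2 is the flavone whose ring A carries it at C8. All structures were checked against the target and no correction was needed.

## Structural features

Lanaroflavone consists of two apigenin-type 2-aryl-4H-chromen-4-ones, each with an oxygenated benzo ring A, a 4-pyranone ring C and a para-oxygenated phenyl ring B. The two units are joined by one diaryl ether oxygen that runs from C4' of ring B of unit 1 to C8 of ring A of unit 2. The molecule has no stereocentre and no stereogenic axis, so no stereocentres stand next to each other and the whole problem is one of regiochemistry and of telling two nearly identical halves apart. Five phenols are free in the target: 5-OH and 7-OH in each unit (the 5-OH groups chelated to C4=O) and 4'-OH in unit 2; the polyphenol is sensitive to oxidation in base. The fragile part is the 5,7-dihydroxy-8-aryloxychromone of unit 2: under hot protic acid ring C can open and close again through the other ortho oxygen, which would move the ether from C8 to C6. The real difficulty is to place the ether at C8 of unit 2, a carbon flanked by C7–O and C8a–O1 that is hard to arylate late, and to build the second chromone without protecting-group traffic. The key step exploits ring A of unit 1, which carries nothing but 5-OH, 7-OH, O1 and the C4a–C4 bond: it is a phloroglucinol nucleus with three equivalent C–H and three equivalent OH groups. Acylation at any carbon and closure through either neighbouring hydroxyl therefore forms C4–C4a and O1–C2 of the same chromone.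

## Logic of the disconnections

**16 ⇒ 15.** The three O–CH3 bonds on O5, O7 and O4' of unit 2 are cut. Methyl is the one phenol mask that survives AlCl3, hot KOH, iodine in DMSO at 130 °C and a 240 °C melt. Because unit 1 is never protected, only three ethers have to be cleaved at the end. The forward step must cleave all three, including the slow one at O7, under cold aprotic Lewis-acid conditions in which ring C of unit 2 does not open and re-close and the diaryl ether is untouched.

**15 ⇒ 11 + 12.** C4–C4a and O1–C2 of unit 1 are cut, which opens ring C of that unit. The cut is made here because 12 is threefold symmetric, so no regiochemical question can arise and no protection is needed. It removes a whole chromone and leaves a linear β-ketoester that carries the finished unit 2. The forward step must deliver the acyl group to carbon rather than oxygen, must run without acid so that the chromone and not the coumarin closes, and must leave unit 2 inert.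

**11 ⇒ 9 (through 10).** The bond between the aroyl carbon and the methylene carbon is cut, a two-carbon homologation of a carboxylic acid. This returns the problem to a stable, crystalline acid. The forward step must activate only the carboxyl group and must use a C-nucleophile mild enough not to open ring C of unit 2.

**9 ⇒ 8.** O1–C2 of unit 2 is cut and two hydrogens are restored at C2 and C3. The precursor has a single hydroxyl ortho to the enone carbonyl, so closure can only give the 8-aryloxy chromone. The heterocycle is simplified to an open enone. The forward oxidation must tolerate the free acid and must not iodinate the electron-rich ring.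

**8 ⇒ 5 + 6 (through 7).** The Cα=Cβ bond of the enone and the ester O–CH3 link are cut. An aldol condensation brings in three carbons and ring B of unit 2 from a cheap aldehyde, and the same hydroxide unmasks the acid. The forward step must hydrolyse the ester before 6 is added, so that the aldehyde never meets hot base, and must give the E-enone by thermodynamic dehydration.

**5 ⇒ 3 (through 4).** The aryl–acetyl bond and one O–CH3 bond are cut. The two free positions of the electron-rich ring of 3 are equivalent, so acylation is unambiguous. The forward step must then cleave the methoxy group that lies between the acetyl group and the aryloxy carbon, and only that one; this decision fixes C8 rather than C6 of unit 2.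

**3 ⇒ 1 + 2.** The ether C–O bond on the benzoate side (the future C4'–O of unit 1) is cut. The hindered, electron-rich ring acts as nucleophile and the ester-bearing ring as electrophile, which avoids arylating a doubly flanked hydroxyl on a finished chromone. Both pieces are commercial. The forward step is a nucleophilic aromatic substitution on a moderately activated fluoride by a di-ortho-substituted phenoxide, which must be kept from oxidation and from attacking the ester methyl group.

## Other disconnections considered

**Alternative 1:** The cut is C3'–C4' and C5'–C6' of ring B of unit 1, so that this benzene ring is built from methyl coumalate A2 and 2-(ethynyloxy)-1,3,5-trimethoxybenzene A3 (to be made from 1).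
- *Forward key step:* an inverse-demand [4+2] cycloaddition in which the nucleophilic terminal carbon of A3 bonds to C6 of A2 and the oxygen-bearing carbon to C3, then loss of CO2 to give methyl 4-(2,4,6-trimethoxyphenoxy)benzoate A1.
- *In its favour:* polarisation of both partners should give the para isomer only, the conditions are neutral and metal-free, and it avoids substitution at a weakly activated fluoroarene. On that last point it is better than step 1.
- *Against it:* A3 needs two extra operations on the oxidation-sensitive phenol 1 under strong base and is a heat-sensitive ynol ether; the step builds a benzene ring that can be bought; and it touches neither the C8/C6 question of unit 2 nor ring C of unit 1.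
- *Comparison:* A1 is the same substance as 3, so everything after it is identical to the chosen route, including step 6. Mechanistically the two are equal in regiochemical certainty. In step economy the alternative is worse, about three operations against one. It is a possible substitute for step 1, not for the key step.

**Alternative 2:** The cut is O1–C2 in both units, leading back to the bis-chalcone A4.
- *Forward key step:* anodic oxidation of iodide generates the iodinating species, and each 2'-hydroxychalcone closes by oxa-Michael addition, α-iodination and loss of HI, giving lanaroflavone pentamethyl ether A5. This is the electrochemical, twofold version of step 4.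
- *In its favour:* one operation closes both pyranone rings, there is no 240 °C melt and no two-carbon homologation, the oxidant is electricity with a catalytic mediator, and unit 1 has only one ortho hydroxyl so its closure is unambiguous. In mildness of the ring-forming step it is better than the chosen plan.
- *Against it:* A4 requires a central piece with both an acetyl group and an aromatic aldehyde, so the two crossed aldol condensations need ordering or protection. Unit 1 arrives with two more methyl ethers, so five must be cleaved, including a second slow one at O7, with longer exposure of unit 2 to Lewis acid. Iodine generated at the anode next to very electron-rich rings could iodinate them, and both cyclisations must go to completion.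
- *Comparison:* unit 2 meets the same C8/C6 decision as in step 2, so the two plans are equal there. The step count is similar, about seven. The chosen plan is better in that unit 1 is born unprotected and only three ethers remain.

**Alternative 3:** The cut is C2–C3 in both units, leading back to the bis-ester A6.
- *Forward key step:* base generates both acetyl enolates of A6, each attacks its neighbouring aryl ester carbonyl, and the bis(1,3-diketone) A7 results with both phenols freed. A separate acid cyclodehydration would then give A5, followed by fivefold demethylation.
- *In its favour:* the intramolecular acyl shift is reliable, sets the regiochemistry of each half automatically, runs at low temperature and needs neither an oxidation nor a melt. It is better than the chosen plan in thermal mildness and in not depending on C- against O-acylation.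
- *Against it:* A6 must be assembled from 7 by two different esterifications, one on its hindered chelated phenol and one of its carboxyl group with another ortho-acetylphenol. Activating the carboxyl group of 7 beside its own phenol invites self-condensation, so ordering or protection is needed. The aryl benzoate of unit 1 is an active ester exposed to strong base. A7 still needs ring closure and then cleavage of five ethers.
- *Comparison:* the plans are equal in how unit 2 is handled. In step economy the alternative is worse, about nine operations against seven, and it ends with more protecting groups to remove.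

Key step: step 6

## Route

**Step 1**
Reactants: 1 2,4,6-trimethoxyphenol; 2 methyl 4-fluorobenzoate
Product: 3 methyl 4-(2,4,6-trimethoxyphenoxy)benzoate
Conditions: Cs2CO3, degassed DMSO, 110 °C, Ar
Reagents that add atoms: none
Why: Nucleophilic aromatic substitution (addition–elimination): the cesium phenoxide of 1 adds para to the ester, the anionic adduct is stabilised by the CO2Me group and fluoride leaves; oxygen-free DMSO protects the electron-rich phenoxide and a slight excess of 2 covers any loss to ester cleavage.

**Step 2**
Reactants: 3 methyl 4-(2,4,6-trimethoxyphenoxy)benzoate
Product: 5 methyl 4-(3-acetyl-2-hydroxy-4,6-dimethoxyphenoxy)benzoate, via trimethoxy ketone 4 (not isolated)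
Conditions: AcCl, AlCl3 (3.5 equiv), CH2Cl2, 0 °C → rt; aq HCl
Reagents that add atoms: acetyl chloride, CC(=O)Cl
Why: Friedel–Crafts acylation at one of the two equivalent positions of the trimethoxy ring (the benzoate ring is deactivated), then chelation-controlled AlCl3 demethylation ortho to the ketone; of the two ortho methoxy groups the one between the acetyl group and the aryloxy carbon is twisted out of the ring plane, is the more basic and the more strained, and should be the one cleaved, as in the known behaviour of 2,3,4,6-tetraoxygenated acetophenones.

**Step 3**
Reactants: 5 methyl 4-(3-acetyl-2-hydroxy-4,6-dimethoxyphenoxy)benzoate; 6 4-methoxybenzaldehyde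
Product: 8 4-{2-hydroxy-4,6-dimethoxy-3-[(2E)-3-(4-methoxyphenyl)prop-2-enoyl]phenoxy}benzoic acid, via keto acid 7 (not isolated)
Conditions: KOH, EtOH–H2O, 60 °C, 2 h; then 6, rt, 48 h; aq HCl
Reagents that add atoms: potassium hydroxide, [K+].[OH-]
Why: Saponification of the methyl ester followed in the same pot by Claisen–Schmidt condensation of the methyl ketone with the non-enolisable aldehyde; E1cB dehydration gives the conjugated E-enone as the thermodynamic product, and any flavanone formed by closure is carried to the same flavone in step 4.

**Step 4**
Reactants: 8 4-{2-hydroxy-4,6-dimethoxy-3-[(2E)-3-(4-methoxyphenyl)prop-2-enoyl]phenoxy}benzoic acid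
Product: 9 4-{[5,7-dimethoxy-2-(4-methoxyphenyl)-4-oxo-4H-chromen-8-yl]oxy}benzoic acid
Conditions: I2 (10 mol%), DMSO, 130 °C
Reagents that add atoms: none
Why: Iodine-catalysed oxidative cyclisation of a 2'-hydroxychalcone (oxa-Michael closure, α-iodination, loss of HI, with DMSO re-oxidising iodide); the only hydroxyl ortho to the enone is the one next to the aryloxy carbon, so the ether must end at C8.

**Step 5**
Reactants: 9 4-{[5,7-dimethoxy-2-(4-methoxyphenyl)-4-oxo-4H-chromen-8-yl]oxy}benzoic acid
Product: 11 ethyl 3-(4-{[5,7-dimethoxy-2-(4-methoxyphenyl)-4-oxo-4H-chromen-8-yl]oxy}phenyl)-3-oxopropanoate, via acyl imidazolide 10 (not isolated)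
Conditions: CDI, THF–DMF, rt, 2 h; then Mg(O2CCH2CO2Et)2, 45 °C, 16 h; dilute aq HCl
Reagents that add atoms: magnesium bis(ethyl malonate), CCOC(=O)CC(=O)[O-].CCOC(=O)CC(=O)[O-].[Mg+2]; 1,1'-carbonyldiimidazole, O=C(n1ccnc1)n1ccnc1 (its imidazole ring is present in 10 only)
Why: Masamune–Brooks homologation: the imidazolide is C-acylated by the magnesium chelate of the malonate half-ester and the adduct loses CO2; the conditions are nearly neutral, so ring C of unit 2 is not opened.

**Step 6**
Reactants: 11 ethyl 3-(4-{[5,7-dimethoxy-2-(4-methoxyphenyl)-4-oxo-4H-chromen-8-yl]oxy}phenyl)-3-oxopropanoate; 12 phloroglucinol (benzene-1,3,5-triol, anhydrous)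
Product: 15 lanaroflavone trimethyl ether (5,7-dihydroxy-2-(4-{[5,7-dimethoxy-2-(4-methoxyphenyl)-4-oxo-4H-chromen-8-yl]oxy}phenyl)-4H-chromen-4-one), via aroylketene 13 (not isolated), via diketone 14 (not isolated)
Conditions: anhydrous 12 (3 equiv), neat melt, 240 °C, N2 sweep, no catalyst, 1 h
Reagents that add atoms: none
Why: Mentzer pyrone synthesis, the acid-free thermal condensation of a phenol with a β-ketoester. At 240 °C 11 should lose ethanol to aroylketene 13 (direct attack on the ester carbonyl would lead to the same intermediate), and the ketene carbon is taken up by a ring carbon of 12, the soft nucleophilic site of its keto–enol system, which forms C4–C4a and gives diketone 14. O-Acylation of 12 is reversible at this temperature, whereas 14 is drained irreversibly: its ortho hydroxyl adds to the aroyl carbonyl (6-exo-trig) and loss of water gives the aromatic 4-pyranone, forming O1–C2 and closing ring C of unit 1. No stereocentre is created. Three selectivities are needed: chromone against 4-arylcoumarin, secured by the absence of acid, without which the ketone carbonyl is not activated for the Pechmann-type hydroxyalkylation; mono- against poly-acylation, secured by the excess of 12 and by the deactivation of the ring once it carries the chelated acyl group; and regiochemistry, which does not arise because all three carbons and all three hydroxyls of 12 are equivalent. The N2 sweep removes ethanol and water so that 11 is not hydrolysed and decarboxylated, and unit 2, fully methylated and without acidic or nucleophilic sites, should be a spectator.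

**Step 7**
Reactants: 15 lanaroflavone trimethyl ether
Product: 16 lanaroflavone (5,7-dihydroxy-2-(4-{[5,7-dihydroxy-2-(4-hydroxyphenyl)-4-oxo-4H-chromen-8-yl]oxy}phenyl)-4H-chromen-4-one)
Conditions: BBr3 (15 equiv), CH2Cl2, −78 °C → rt, 36 h; ice-water, 0 °C
Reagents that add atoms: none
Why: Lewis-acid cleavage of aryl methyl ethers (O–B coordination, then bromide attack at methyl); the chelated 5-methoxy group goes first and the excess covers the free phenols of unit 1; diaryl ethers are not cleaved, and the cold aprotic conditions and cold quench avoid the acid-induced opening and re-closure of ring C that would shift the ether to C6.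

## Compound list

1 | 2,4,6-trimethoxyphenol | COc1cc(OC)c(O)c(OC)c1 | starting material
2 | methyl 4-fluorobenzoate | COC(=O)c1ccc(F)cc1 | starting material
3 | methyl 4-(2,4,6-trimethoxyphenoxy)benzoate | COC(=O)c1ccc(Oc2c(OC)cc(OC)cc2OC)cc1 | intermediate
4 | methyl 4-(3-acetyl-2,4,6-trimethoxyphenoxy)benzoate | COC(=O)c1ccc(Oc2c(OC)cc(OC)c(C(C)=O)c2OC)cc1 | intermediate (not isolated)
5 | methyl 4-(3-acetyl-2-hydroxy-4,6-dimethoxyphenoxy)benzoate | COC(=O)c1ccc(Oc2c(OC)cc(OC)c(C(C)=O)c2O)cc1 | intermediate
6 | 4-methoxybenzaldehyde | COc1ccc(C=O)cc1 | starting material
7 | 4-(3-acetyl-2-hydroxy-4,6-dimethoxyphenoxy)benzoic acid (in the flask as its dipotassium salt) | CC(=O)c1c(OC)cc(OC)c(Oc2ccc(C(=O)O)cc2)c1O | intermediate (not isolated)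
8 | 4-{2-hydroxy-4,6-dimethoxy-3-[(2E)-3-(4-methoxyphenyl)prop-2-enoyl]phenoxy}benzoic acid | COc1ccc(/C=C/C(=O)c2c(OC)cc(OC)c(Oc3ccc(C(=O)O)cc3)c2O)cc1 | intermediate
9 | 4-{[5,7-dimethoxy-2-(4-methoxyphenyl)-4-oxo-4H-chromen-8-yl]oxy}benzoic acid | COc1ccc(-c2cc(=O)c3c(OC)cc(OC)c(Oc4ccc(C(=O)O)cc4)c3o2)cc1 | intermediate
10 | 1-(4-{[5,7-dimethoxy-2-(4-methoxyphenyl)-4-oxo-4H-chromen-8-yl]oxy}benzoyl)imidazole | COc1ccc(-c2cc(=O)c3c(OC)cc(OC)c(Oc4ccc(C(=O)n5ccnc5)cc4)c3o2)cc1 | intermediate (not isolated)
11 | ethyl 3-(4-{[5,7-dimethoxy-2-(4-methoxyphenyl)-4-oxo-4H-chromen-8-yl]oxy}phenyl)-3-oxopropanoate | CCOC(=O)CC(=O)c1ccc(Oc2c(OC)cc(OC)c3c(=O)cc(-c4ccc(OC)cc4)oc23)cc1 | intermediate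
12 | phloroglucinol (benzene-1,3,5-triol) | Oc1cc(O)cc(O)c1 | starting material
13 | 3-(4-{[5,7-dimethoxy-2-(4-methoxyphenyl)-4-oxo-4H-chromen-8-yl]oxy}phenyl)-3-oxoprop-1-en-1-one (aroylketene) | O=C=CC(=O)c1ccc(Oc2c(OC)cc(OC)c3c(=O)cc(-c4ccc(OC)cc4)oc23)cc1 | intermediate (not isolated)
14 | 1-(4-{[5,7-dimethoxy-2-(4-methoxyphenyl)-4-oxo-4H-chromen-8-yl]oxy}phenyl)-3-(2,4,6-trihydroxyphenyl)propane-1,3-dione | O=C(CC(=O)c1c(O)cc(O)cc1O)c1ccc(Oc2c(OC)cc(OC)c3c(=O)cc(-c4ccc(OC)cc4)oc23)cc1 | intermediate (not isolated)
15 | lanaroflavone trimethyl ether (unit 1 free; 5-, 7- and 4'-OMe on unit 2) | O=c1cc(-c2ccc(Oc3c(OC)cc(OC)c4c(=O)cc(-c5ccc(OC)cc5)oc34)cc2)oc2cc(O)cc(O)c12 | intermediate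
16 | lanaroflavone | O=c1cc(-c2ccc(Oc3c(O)cc(O)c4c(=O)cc(-c5ccc(O)cc5)oc34)cc2)oc2cc(O)cc(O)c12 | target

## Step count and risks

Total step count: 7. Longest linear sequence: 7 steps (1 → 16); compounds 2, 6 and 12 enter as purchased partners.

**Step 6 (key step).** The most likely failure is loss of the β-ketoester before it acylates: water released by the cyclodehydration, or left in the triol, hydrolyses it and the acid decarboxylates. The second is closure by the Pechmann pathway if traces of acid are present. Poor mixing of a high-melting ketoester in the melt would make both worse. The fallback sets out from 9 and returns at 15. The acid 9 is converted with oxalyl chloride and catalytic DMF to 4-{[5,7-dimethoxy-2-(4-methoxyphenyl)-4-oxo-4H-chromen-8-yl]oxy}benzoyl chloride F1. F1 is added at −78 °C to the lithium polyanion made from 2,4,6-trihydroxyacetophenone and excess LiN(SiMe3)2 in THF. Acylation at the enolate carbon should give diketone 14, this time isolated, which is closed to 15 by warming in acetic acid with a little H2SO4. Ring A of unit 1 is then brought in with its acetyl group already on carbon, so the C- against O-acylation question disappears.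

**Step 2.** The risk is cleavage of the less hindered ortho methoxy group, or of both, instead of the one next to the aryloxy carbon. That would place the free hydroxyl on the wrong side of the ketone and lead to closure towards C6. The fallback sets out from 1 and returns at 5. Acetylation of the free phenol 1 with acetyl chloride and AlCl3 should cleave the methoxy group lying between the new acetyl group and the aluminium phenoxide, since it is held by both chelates. This should give 1-(2,3-dihydroxy-4,6-dimethoxyphenyl)ethan-1-one F2. Its dianion (Cs2CO3, DMSO) should be arylated by 2 at the non-chelated, more nucleophilic oxygen, giving 5.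

**Step 1.** The risk is slow addition–elimination at the weakly activated fluoroarene by a doubly ortho-substituted phenoxide, which leaves time for attack of the phenoxide on the ester methyl group and for air oxidation of the phenoxide. The fallback sets out from 1 and returns at 7. Substitution on the much more activated 4-fluorobenzaldehyde (K2CO3, DMF, 100 °C) should give 4-(2,4,6-trimethoxyphenoxy)benzaldehyde F3. Pinnick oxidation (NaClO2, NaH2PO4, 2-methylbut-2-ene) gives 4-(2,4,6-trimethoxyphenoxy)benzoic acid F4. Acetylation with demethylation as in step 2, with one more equivalent of AlCl3, should give 7 directly, which then needs only the aldol half of step 3.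

**Step 7.** The risks are incomplete cleavage of the 7- and 4'-methyl ethers of unit 2, and acid-induced opening and re-closure of ring C of unit 2 if the mixture or the quench becomes warm and protic. The fallback sets out from 15 and returns at 16 in two stages. BCl3 in CH2Cl2 at 0 °C should remove only the chelated 5-methyl group and give lanaroflavone dimethyl ether (unit 2: 5-OH free, 7-OMe and 4'-OMe kept) F5. NaSEt in DMF at 130 °C should then remove the two remaining methyl groups by nucleophilic attack at carbon under basic conditions, in which the acid-induced rearrangement cannot occur.

## Further compounds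

F1 | step 6 | 4-{[5,7-dimethoxy-2-(4-methoxyphenyl)-4-oxo-4H-chromen-8-yl]oxy}benzoyl chloride | COc1ccc(-c2cc(=O)c3c(OC)cc(OC)c(Oc4ccc(C(=O)Cl)cc4)c3o2)cc1
F2 | step 2 | 1-(2,3-dihydroxy-4,6-dimethoxyphenyl)ethan-1-one | CC(=O)c1c(OC)cc(OC)c(O)c1O
F3 | step 1 | 4-(2,4,6-trimethoxyphenoxy)benzaldehyde | COc1cc(OC)c(Oc2ccc(C=O)cc2)c(OC)c1
F4 | step 1 | 4-(2,4,6-trimethoxyphenoxy)benzoic acid | COc1cc(OC)c(Oc2ccc(C(=O)O)cc2)c(OC)c1
F5 | step 7 | lanaroflavone dimethyl ether (5,7-dihydroxy-2-(4-{[5-hydroxy-7-methoxy-2-(4-methoxyphenyl)-4-oxo-4H-chromen-8-yl]oxy}phenyl)-4H-chromen-4-one) | O=c1cc(-c2ccc(Oc3c(OC)cc(O)c4c(=O)cc(-c5ccc(OC)cc5)oc34)cc2)oc2cc(O)cc(O)c12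
A1 | alternative 1 | methyl 4-(2,4,6-trimethoxyphenoxy)benzoate | COC(=O)c1ccc(Oc2c(OC)cc(OC)cc2OC)cc1
A2 | alternative 1 | methyl coumalate (methyl 2-oxo-2H-pyran-5-carboxylate) | COC(=O)c1ccc(=O)oc1
A3 | alternative 1 | 2-(ethynyloxy)-1,3,5-trimethoxybenzene | C#COc1c(OC)cc(OC)cc1OC
A4 | alternative 2 | (2E)-1-(2-hydroxy-4,6-dimethoxyphenyl)-3-[4-({2-hydroxy-4,6-dimethoxy-3-[(2E)-3-(4-methoxyphenyl)prop-2-enoyl]phenyl}oxy)phenyl]prop-2-en-1-one (bis-chalcone) | COc1ccc(/C=C/C(=O)c2c(OC)cc(OC)c(Oc3ccc(/C=C/C(=O)c4c(O)cc(OC)cc4OC)cc3)c2O)cc1
A5 | alternative 2 | lanaroflavone pentamethyl ether | COc1ccc(cc1)-c1cc(=O)c2c(OC)cc(OC)c(Oc3ccc(cc3)-c3cc(=O)c4c(OC)cc(OC)cc4o3)c2o1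
A6 | alternative 3 | 2-acetyl-3,5-dimethoxyphenyl 4-{3-acetyl-4,6-dimethoxy-2-[(4-methoxybenzoyl)oxy]phenoxy}benzoate (bis-ester) | CC(=O)c1c(OC)cc(OC)cc1OC(=O)c1ccc(Oc2c(OC)cc(OC)c(C(C)=O)c2OC(=O)c2ccc(OC)cc2)cc1
A7 | alternative 3 | bis(ortho-hydroxyaryl 1,3-diketone) diaryl ether | COc1cc(OC)c(C(=O)CC(=O)c2ccc(Oc3c(OC)cc(OC)c(C(=O)CC(=O)c4ccc(OC)cc4)c3O)cc2)c(O)c1
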